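The numbers of this flask are assumed.

The product J.L grows out of J, so what these flasks can offer it starts with how much J stands at the end of the run, and that is my question here.

| setting | teal | red | ochre | blue |
|---|---|---|---|---|
| X | 0.0050 M | 0.0050 M | 0.0050 M | 0.0050 M |
| E | 6.00 mM | 6.00 mM | 6.00 mM | 6.00 mM |
| Z | 0.250 mM | 0.250 mM | 0.250 mM | 0.250 mM |
| temperature | 50 °C | 20 °C | 5 °C | 35 °C |
| time | 30 s | 30 s | 30 s | 30 s |

    E → Q (k1 = 0.084 s⁻¹, Ea1 = 69.0 kJ mol⁻¹)
    E → L (k2 = 0.063 s⁻¹, Ea2 = 83.0 kJ mol⁻¹)
    X ⇌ J (K3 = 0.26, k3 = 0.26 s⁻¹, Ea3 = 68.0 kJ mol⁻¹, ΔH3 = −71.0 kJ mol⁻¹)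
    J + L ⇌ J.L (K4 = 150 M⁻¹, k4 = 2.8 M⁻¹ s⁻¹, Ea4 = 47.0 kJ mol⁻¹, ΔH4 = −9.00 kJ mol⁻¹)
    L + Z → L.Z (k5 = 5.0 M⁻¹ s⁻¹, Ea5 = 43.0 kJ mol⁻¹)
    (constants at 20 °C)

- constants are those at 20 °C; use the activation energies and enthalpies for any other temperature

- the flask with the highest amount of J, in percent of the X charged ("all alike" if they lie within 1.5 percentage points) (teal / red / ochre / blue / all alike)
- final J, as a percentage of the X charged, in teal
- final J, as a percentage of the X charged, in red
- final J, as a percentage of the X charged, in ochre
- final J, as a percentage of the X charged, in blue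

I begin with ochre, at 5 °C, and come at its J by two ways. The first asks where the step from X to J stops. Shifted by its enthalpy, the equilibrium constant there is 1.25, which gives an equilibrium share of J among X and J of

share = K / (1 + K) = 55.6 %

The second way asks how fast J is made. The forward constant in ochre is 0.0578 s⁻¹, and first-order loss of X over 30 s gives

forward conversion = 82.3 %

The two part by 27 percentage points. The second way cheats: it piles up J as if none went back, but J returns to X with a constant of 0.0462 s⁻¹. Both constants work on one gap to equilibrium, so the gap closes with their sum: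

relaxation half-life = ln(2) / (forward + reverse) = 6.67 s

This relaxation half-life is the clock I carry on. Ochre's run holds 4.50 of them, so the first way cheats a little as well, since this clock puts ochre 95.6 % of the way to equilibrium at the end of the run. Hence

J in ochre = share × way travelled = 53.1 %

Even with the whole 6.00 mM of E counted as L, J leaks into J.L in ochre at a pseudo-first-order 0.00594 s⁻¹, slower than the relaxation, so I set it aside.

The warmer flasks, reckoned the same way:

red: K 0.26, half-life 0.550 s, J 20.6 %

blue: K 0.0630, half-life 0.0406 s, J 5.92 %

teal: K 0.0174, half-life 0.00342 s, J 1.71 %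

Because these half-lives are short against 30 s, I take the equilibrium share itself in these three flasks, which is thermodynamic control. My highest flask is ochre.

The forecast also names ochre, with 1.7 % in teal, 20.1 % in red, 52.4 % in ochre and 5.8 % in blue, on the ground that “J reaches or nearly reaches this equilibrium” within the run. In ochre my figure stands a little higher than its own, and in red too.

The flask gives 1.70 % of the X charged in teal, 20.0 % in red, 52.5 % in ochre and 5.83 % in blue, so ochre holds the most J. J.L in ochre stands at 0.861 % of the X charged at that moment. On the clock of 6.67 s, the ochre reading is 94.4 % of the equilibrium share, against 95.6 % counted. The teal recipe run at 25 °C has K 0.160 and a relaxation half-life of 0.230 s, hence 131 half-lives and a share of 13.8 %; that flask gives 13.4 %.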